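**Retrosynthetic overview**
1. The chroman ring closes last. Cutting the aryl–CH2 and O–CMe2 bonds gives a free p-hydroxybenzyl butenolide plus isoprene as the dimethylallyl cation source. Aromatic prenylation and phenol-onto-alkene closure then run in one pot.
2. The butenolide ring closes first. Cutting the C(quaternary)–C(Ph) aldol bond and the lactone acyl–O bond gives two different arylpyruvates.
3. The donor is phenylpyruvate as its S-ethyl thioester, a mimic of the carrier-bound thioester, so lactonisation acts as the off-loading step. The acceptor is methyl 4-hydroxyphenylpyruvate. One catalytic enantioselective hetero-aldol/lactonisation sets the only stereocentre (R).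
4. Each partner is made in one step from a commercial arylpyruvic acid, with no protecting groups. Ring order: butenolide, then prenylation, then chroman, as in the presumed biogenesis.

Assumption: all arylpyruvates are written as keto tautomers although they exist largely as (Z)-enols, and the thiourea pseudo-enantiomer is chosen to direct Re-face attack; this is checked on the first run by ECD and optical rotation against the natural (R)-series, and the quinine- and quinidine-series catalysts are equally available.

**Step 1**
Reactants: 1 4-hydroxyphenylpyruvic acid
Product: 2 methyl 3-(4-hydroxyphenyl)-2-oxopropanoate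
Conditions: MeI (1.2 equiv), KHCO3 (1.1 equiv), DMF, 0 °C to rt
Reagents that add atoms: iodomethane, CI
Why: Carboxylate SN2 O-alkylation, in which bicarbonate deprotonates only the carboxylic acid (not the phenol or the enol), so MeI methylates the carboxylate alone and the medium never becomes basic enough to start self-aldol condensation; no stereocentre is formed.

**Step 2**
Reactants: 3 phenylpyruvic acid
Product: 4 S-ethyl 2-oxo-3-phenylpropanethioate
Conditions: EtSH (1.5 equiv), DCC (0.95 equiv), DMAP (5 mol %), CH2Cl2, 0 °C, 2 h; filter, cold 0.5 M HCl wash, short SiO2 plug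
Reagents that add atoms: ethanethiol, CCS
Why: Steglich-type carbodiimide thioesterification, in which the soft thiol outcompetes the enol OH for the activated acyl species and the slight excess of acid 3 keeps DMAP protonated so that the base-sensitive product does not self-condense; no stereocentre is formed.

**Step 3**
Reactants: 4 S-ethyl 2-oxo-3-phenylpropanethioate; 2 methyl 3-(4-hydroxyphenyl)-2-oxopropanoate
Product: 7 methyl (2R)-4-hydroxy-2-(4-hydroxybenzyl)-5-oxo-3-phenyl-2,5-dihydrofuran-2-carboxylate, via aldol adduct 5 (not isolated), via keto lactone 6 (not isolated)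
Conditions: 2 (2.0 equiv), N-[3,5-bis(trifluoromethyl)phenyl]thiourea of 9-amino-9-deoxy-epi-quinine or -epi-quinidine (10 mol %, pseudo-enantiomer giving the (R)-butenolide), 4 Å MS, CH2Cl2, Ar, −30 °C; 4 (1.0 equiv) added over 12 h by syringe pump; then 1 M HCl
Reagents that add atoms: none
Why: Proposed new method: the quinuclidine nitrogen deprotonates the more acidic, fully enolised thioester 4 while the thiourea N–H pair binds the 1,2-dicarbonyl of the keto tautomer of 2, so with the chosen pseudo-enantiomer the enolate carbon attacks the Re face of the ketone to give the (R)-tertiary aldolate 5; this is trapped at once by 5-exo-trig attack on the α-keto thioester (EtSH is about five pKa units better as a leaving group than MeOH, and the thiourea serves as an oxyanion hole), so only adducts with 4 as donor go forward while adducts with 2 as donor can only revert; slow addition of 4 into excess 2 suppresses 4+4 dimerisation, and enolisation of 6 to 7 erases the benzylic centre so that only the quaternary centre counts; the closest known reaction types are the amine- or Cu(II)-bisoxazoline-catalysed homo-aldol/lactonisation of pyruvates to isotetronic acids, the base-mediated dimerisation of methyl arylpyruvates to butenolides, and the bifunctional cinchona-catalysed enantioselective addition of carbon acids (nitroaldol, aldol) to α-keto esters.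

**Step 4**
Reactants: 7 methyl (2R)-4-hydroxy-2-(4-hydroxybenzyl)-5-oxo-3-phenyl-2,5-dihydrofuran-2-carboxylate; 8 isoprene
Product: 10 4'-dehydroxy aspernolide A (target), via ortho-prenylphenol 9 (not isolated)
Conditions: isoprene (2–3 equiv, in portions), AgOTf (10 mol %), ClCH2CH2Cl, sealed tube, rt to 40 °C; stop at about 85 % conversion
Reagents that add atoms: none
Why: Metal-triflate-catalysed Friedel–Crafts prenylation followed by intramolecular Markovnikov hydroalkoxylation (the known one-pot phenol + isoprene to 2,2-dimethylchroman annulation), in which protonated isoprene is the same dimethylallyl cation that DMAPP delivers, the para position is blocked and the two ortho positions are equivalent, the alkene of 9 then closes 6-endo onto the phenol oxygen (acid cyclisation of such prenylphenol butenolides to chromans is established), any O-prenylation of the enol is reversible under acid, and the quaternary (R)-centre flanked by ester and lactone cannot ionise and is untouched.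

**Compound list**
1 | 4-hydroxyphenylpyruvic acid | O=C(O)C(=O)Cc1ccc(O)cc1 | starting material
2 | methyl 3-(4-hydroxyphenyl)-2-oxopropanoate | COC(=O)C(=O)Cc1ccc(O)cc1 | intermediate
3 | phenylpyruvic acid | O=C(O)C(=O)Cc1ccccc1 | starting material
4 | S-ethyl 2-oxo-3-phenylpropanethioate | CCSC(=O)C(=O)Cc1ccccc1 | intermediate
5 | methyl (2R)-5-(ethylsulfanyl)-2-hydroxy-2-(4-hydroxybenzyl)-4,5-dioxo-3-phenylpentanoate (C3 epimers, not isolated) | COC(=O)[C@@](O)(Cc1ccc(O)cc1)C(c1ccccc1)C(=O)C(=O)SCC | intermediate
6 | methyl (2R)-2-(4-hydroxybenzyl)-4,5-dioxo-3-phenyltetrahydrofuran-2-carboxylate (C3 epimers, not isolated) | COC(=O)[C@]1(Cc2ccc(O)cc2)OC(=O)C(=O)C1c1ccccc1 | intermediate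
7 | methyl (2R)-4-hydroxy-2-(4-hydroxybenzyl)-5-oxo-3-phenyl-2,5-dihydrofuran-2-carboxylate | COC(=O)[C@]1(Cc2ccc(O)cc2)OC(=O)C(O)=C1c1ccccc1 | intermediate
8 | isoprene | C=CC(C)=C | starting material
9 | methyl (2R)-4-hydroxy-2-[4-hydroxy-3-(3-methylbut-2-en-1-yl)benzyl]-5-oxo-3-phenyl-2,5-dihydrofuran-2-carboxylate (not isolated) | COC(=O)[C@]1(Cc2ccc(O)c(CC=C(C)C)c2)OC(=O)C(O)=C1c1ccccc1 | intermediate
10 | 4'-dehydroxy aspernolide A, methyl (2R)-2-[(2,2-dimethylchroman-6-yl)methyl]-4-hydroxy-5-oxo-3-phenyl-2,5-dihydrofuran-2-carboxylate | COC(=O)[C@]1(Cc2ccc3c(c2)CCC(C)(C)O3)OC(=O)C(O)=C1c1ccccc1 | target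

**Total step count:** 4. **Longest linear sequence:** 3 (1 → 2 → 7 → 10, or 3 → 4 → 7 → 10).

**Steps most likely to fail**

Step 3 is the riskiest.
- Risks: a reversible aldol step may erode the ee, and the homodimers 4+4 and 2+2 may compete.
- Fallback: it sets out from 4 and 2 and comes back at 7, and the stereocentre is obtained by resolution instead of catalysis. The thioester-driven hetero-condensation is run with an achiral base (DBU, 20 mol %, CH2Cl2/DMF, 0 °C, slow addition of 4) to give the racemic butenolide F1. This is separated by preparative SFC on an immobilised amylose phase. The (R)-enantiomer is 7 and continues, and the (S)-enantiomer F2 is set aside.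

Step 4 comes next.
- Risks: a second prenylation at C8 of the new chroman, isoprene oligomerisation, or stalled conversion on this polyfunctional substrate.
- Fallback: it sets out from 7 and comes back at 9, and replaces cationic C–C bond formation by halogenation and cross-coupling.
  - Mono-iodination ortho to the phenol (NIS 1.0 equiv, cat. TsOH, MeCN, 0 °C) gives the ortho-iodophenol F3.
  - Stille coupling with tributyl(3-methylbut-2-en-1-yl)stannane (Pd(PPh3)4, DMF, 80 °C) gives 9, which is now isolated.
  - Compound 9 is closed to 10 in a separate acid step (cat. p-TsOH, toluene, 60 °C).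

Step 2 is third.
- Risks: self-condensation of 4 once any free base is present, N-acylurea formation, or acylation of the enol OH.
- Fallback: it sets out from 3 and comes back at 4, and masks the enol and activates the carboxyl group at the same time under acid.
  - 2,2-Dimethoxypropane with cat. CSA in CH2Cl2 (MeOH removed over sieves) gives (Z)-5-benzylidene-2,2-dimethyl-1,3-dioxolan-4-one F4.
  - NaSEt (1.0 equiv, THF, −78 to 0 °C) opens F4 at the acyl carbon with loss of acetone.
  - This delivers 4 as its enolate. With no keto form present, the enolate cannot self-condense.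
  - A cold 1 M HCl quench then releases 4.

**Further compounds**
F1 | step 3 | racemic methyl 4-hydroxy-2-(4-hydroxybenzyl)-5-oxo-3-phenyl-2,5-dihydrofuran-2-carboxylate | COC(=O)C1(Cc2ccc(O)cc2)OC(=O)C(O)=C1c1ccccc1
F2 | step 3 | methyl (2S)-4-hydroxy-2-(4-hydroxybenzyl)-5-oxo-3-phenyl-2,5-dihydrofuran-2-carboxylate | COC(=O)[C@@]1(Cc2ccc(O)cc2)OC(=O)C(O)=C1c1ccccc1
F3 | step 4 | methyl (2R)-4-hydroxy-2-(4-hydroxy-3-iodobenzyl)-5-oxo-3-phenyl-2,5-dihydrofuran-2-carboxylate | COC(=O)[C@]1(Cc2ccc(O)c(I)c2)OC(=O)C(O)=C1c1ccccc1
F4 | step 2 | (Z)-5-benzylidene-2,2-dimethyl-1,3-dioxolan-4-one | CC1(C)OC(=O)/C(=C/c2ccccc2)O1
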